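## Analysis of the target

Target 34 (C36H26O19) is an achiral, linear chain of six benzene rings, A to F, joined by five diaryl ether oxygens. Every ring is para-linked and 1,3,4,5-tetraoxygenated. In each ring C1 carries the oxygen on the ring A side (in ring A the free para hydroxyl), C4 the oxygen on the ring F side (in ring F the central hydroxyl), C3 and C5 hydroxyls, and C2 and C6 hydrogen. Each bridging oxygen therefore joins C4 of one ring, flanked by two oxygenated carbons, to C1 of the next, flanked by two CH. There is no stereocentre and no ring fusion, but the chain is directional: ring A is a 2,4,6-trihydroxyphenyl end and ring F a 3,4,5-trihydroxyphenoxy end. The fourteen free phenols, with a pyrogallol-type ring F and hydroxyquinol-type inner rings, make 34 very polar and easily oxidized to quinones, above all under base and air. The difficulty is five aryl–O–aryl bonds between electron-rich rings, each di-ortho-substituted at one end, to be made in a fixed order on nearly identical rings. The feature used here: in rings B, D and F the ether oxygen on C1 and the hydroxyl on C3 are meta across the unsubstituted C2, and C3, C4 and C5 carry three contiguous oxygens. That is the pattern a benzannulation of an aryloxyalkyne (C1, C2) with a 3-alkoxy-4-oxycyclobutenone (C3 to C6) delivers, so these rings can be built with their ether oxygens already attached.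

## Retrosynthetic reasoning

34 is traced to 33 by cutting thirteen O–alkyl bonds (ten methyl, three ethyl). Alkyl ethers are the only phenol masks that tolerate both ketenes and organolithium reagents, and all of them should fall in one Lewis-acid dealkylation that cannot touch the diaryl ether bonds.

33 is cut in ring F at C2–C3 and C1–C6. C1 and C2 with the E–O–F oxygen come from alkyne 25; C3 to C6 with their three oxygens come from cyclobutenone 28. The E–O–F ether bond is thus never made by arylation: it already exists as the O–C(sp) bond of 25. The forward reaction must be a regioselective benzannulation.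

25 comes from 24 by turning the dichloroethenyl ether, a latent alkyne inert to ketenes, into the ethynyl ether. 24 is cut in ring D at C2–C3 and C1–C6 into the three-ring alkyne 19 and the one-ring cyclobutenone 12. This is the key disconnection. Both ether bonds of ring D enter as easily made O–C(sp) and O–C(sp3) bonds, and the product has two rings more than the larger precursor. The cut is placed here, and not at an aryl–oxygen bond, because every such bond joins a hindered to an electron-rich carbon.

19 comes from 18 in the same way, and 18 is cut in ring B at C2–C3 and C1–C6 into alkyne 3 and again 12. One bifunctional reagent, 12, therefore serves for rings B/C and D/E.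

12 is cut across its four-membered ring into ynol ether 9 and aryloxyketene 11, which comes from acid 8 through acid chloride 10. Cap 28 is cut likewise into 9 and methoxyketene 27 from 26. The forward reaction is a ketene–ynol ether cycloaddition that places the alkoxy group on C3 and the aryloxy or methoxy group on C4.

8 comes from phenol 7 by O-alkylation at the unhindered oxygen. 7 comes from aldehyde 5 by Baeyer–Villiger oxidation, the formyl group serving as latent C1 oxygen. 5 comes from 4, in which only the hindered hydroxyl is free, so the two oxygens of rings C and E are differentiated from the first step.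

3 comes from 2 by elimination, and 2 from phenol 1 by O-vinylation.

## Alternatives that were turned down

Alternative 1: the textbook route cuts all five aryl–oxygen bonds at C1 of rings B to F. The forward key step is an iterated CuI-catalysed Ullmann coupling of a 2,6-dimethoxyphenol chain end with 2-(benzyloxy)-5-bromo-1,3-dimethoxybenzene A1, starting from 1 to give dimer A2, each coupling followed by hydrogenolysis of the benzyl ether. It was turned down because all five bonds rest on the weakest substrate class for copper: a di-ortho-substituted, oxidation-prone phenoxide and an electron-rich aryl bromide. The sequence is strictly linear, about eleven steps with every second one such a coupling on a growing polyether, and it builds no ring of the target.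

Alternative 2: the same aryl–oxygen bonds, made by insertion of a 3,4,5-trioxygenated benzyne into the O–H bond of the hindered phenol. The aryne would come from 3-(benzyloxy)-2,4-dimethoxy-6-(trimethylsilyl)phenyl triflate A3 on fluoride treatment. The phenoxide should add at the aryne carbon remote from the neighbouring methoxy group, which puts the carbanion next to that inductively withdrawing group and gives the correct pattern. It was turned down because each aryne takes up only one oxygen and one hydrogen, so it forms one ether bond per event, as the Ullmann route does. Each unit also needs a multistep silyl triflate on a pentasubstituted benzene, and a hindered, weakly nucleophilic phenoxide invites aryne self-reaction.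

Alternative 3: a union of two phenols of like polarity by one-electron oxidation, as in the oxidative polymerization of 2,6-disubstituted phenols. 2,6-Dimethoxyphenol A4 would couple oxygen to para carbon to give dimer A5 and higher oligomers, with 1 as para-blocked end unit. It was turned down on three grounds:
- The chain length cannot be fixed at six, because every product is a new and more easily oxidized phenol and quinone-ketal redistribution scrambles the lengths.
- The 2,6-dimethoxyphenoxyl radical partitions to para–para C–C coupling, giving diphenoquinone A6.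
- 1 would be oxidized to a quinone instead of ending the chain.

Key step: step 9

Remark: the target is achiral. Compounds 12, 14, 16, 20, 22, 28, 30 and 32 each carry one sp3 stereocentre, are racemic, and lose it on aromatization. Compounds 1, 4, 9 and 26 are taken as commercially available.

Abbreviations used in names:
- Ar1 = 2,4,6-trimethoxyphenyl.
- Ar2 = 4-[(E)-1,2-dichloroethenyloxy]-3,5-dimethoxyphenyl.
- Ar3 = 4-[2-ethoxy-6-methoxy-4-(2,4,6-trimethoxyphenoxy)phenoxy]-2,6-dimethoxyphenyl.
- Ar5 = 4-[2-ethoxy-6-methoxy-4-(Ar3O)phenoxy]-2,6-dimethoxyphenyl.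

## Route

Step 1
Reactants: 1 2,4,6-trimethoxyphenol
Product: 2 2-[(E)-1,2-dichloroethenyloxy]-1,3,5-trimethoxybenzene
Conditions: trichloroethylene, K2CO3, DMF, 70 °C, Ar
Reagents that add atoms: trichloroethylene, ClC=C(Cl)Cl
Why: O-vinylation of a phenoxide with trichloroethylene (elimination to dichloroacetylene, then anti addition of the phenoxide) should give the (E)-dichloroethenyl ether; air is excluded because 1 is easily oxidized.

Step 2
Reactants: 2 2-[(E)-1,2-dichloroethenyloxy]-1,3,5-trimethoxybenzene
Product: 3 2-(ethynyloxy)-1,3,5-trimethoxybenzene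
Conditions: n-BuLi (2.2 equiv), THF, −78 °C; then MeOH, −78 °C
Reagents that add atoms: none
Why: Dehydrochlorination followed by lithium–chlorine exchange converts the dichloroethenyl ether into the lithium aryloxyacetylide, which methanol protonates; at −78 °C ring lithiation between the methoxy groups should not compete, and 3 is used at once as a solution.

Step 3
Reactants: 4 4-hydroxy-3,5-dimethoxybenzaldehyde
Product: 5 4-[(E)-1,2-dichloroethenyloxy]-3,5-dimethoxybenzaldehyde
Conditions: trichloroethylene, K2CO3, DMF, 70 °C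
Reagents that add atoms: trichloroethylene, ClC=C(Cl)Cl
Why: Same O-vinylation as in step 1; only the hindered hydroxyl of 4 is free, so the two oxygen positions of the future rings C and E are differentiated from the outset, and the non-enolizable aldehyde tolerates K2CO3.

Step 4
Reactants: 5 4-[(E)-1,2-dichloroethenyloxy]-3,5-dimethoxybenzaldehyde
Product: 7 4-[(E)-1,2-dichloroethenyloxy]-3,5-dimethoxyphenol, via aryl formate 6 (not isolated)
Conditions: mCPBA, CH2Cl2, rt; aqueous NaHCO3 wash; then cat. K2CO3, MeOH, rt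
Reagents that add atoms: 3-chloroperoxybenzoic acid, OOC(=O)c1cccc(Cl)c1
Why: Baeyer–Villiger oxidation of an electron-rich benzaldehyde (aryl migration favoured by the para oxygen) should give formate 6, which is methanolysed without isolation; the chlorine-deactivated enol ether should resist the peracid.

Step 5
Reactants: 7 4-[(E)-1,2-dichloroethenyloxy]-3,5-dimethoxyphenol
Product: 8 2-{4-[(E)-1,2-dichloroethenyloxy]-3,5-dimethoxyphenoxy}acetic acid
Conditions: NaH (2.2 equiv), BrCH2CO2H, THF, 0 to 60 °C; then aqueous HCl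
Reagents that add atoms: bromoacetic acid, OC(=O)CBr
Why: Williamson etherification of the unhindered sodium phenoxide with sodium bromoacetate should give the aryloxyacetic acid directly.

Step 6
Reactants: 8 2-{4-[(E)-1,2-dichloroethenyloxy]-3,5-dimethoxyphenoxy}acetic acid; 9 ethoxyethyne
Product: 12 4-(Ar2O)-3-ethoxycyclobut-2-en-1-one, via acid chloride 10 (not isolated), via aryloxyketene 11 (not isolated)
Conditions: (COCl)2, cat. DMF, CH2Cl2, 0 °C to rt, evaporate; then 9 (3 equiv), Et3N (slow addition), Et2O, 0 °C to rt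
Reagents that add atoms: none
Why: Dehydrochlorination of 10 gives ketene 11, which should undergo the classical [2+2] cycloaddition with an ynol ether; the ketene carbonyl carbon bonds to the terminal carbon of 9, so ethoxy ends up on C3 and aryloxy on C4.

Step 7
Reactants: 3 2-(ethynyloxy)-1,3,5-trimethoxybenzene; 12 4-(Ar2O)-3-ethoxycyclobut-2-en-1-one
Product: 18 2-(Ar2O)-1-ethoxy-3-methoxy-5-(Ar1O)benzene, via vinylketene 13 (not isolated), via vinylcyclobutenone 14 (not isolated), via dienylketene 15 (not isolated), via cyclohexadienone 16 (not isolated), via phenol 17 (not isolated)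
Conditions: 3 (1.5 equiv), PhMe, 80 then 110 °C; then K2CO3, MeI, DMF, rt
Reagents that add atoms: iodomethane, CI
Why: Danheiser benzannulation: 4π opening of 12 to 13, regioselective [2+2] cycloaddition with ynol ether 3 to 14, 4π opening to 15, 6π electrocyclization to 16 and tautomerization to 17 should build ring B with both ether oxygens in place. Methylation of 17 in the same flask removes the only acidic proton before the organolithium step, and the excess of the cheap alkyne 3 keeps 13 from acylating 17.

Step 8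
Reactants: 18 2-(Ar2O)-1-ethoxy-3-methoxy-5-(Ar1O)benzene
Product: 19 1-ethoxy-2-[4-(ethynyloxy)-3,5-dimethoxyphenoxy]-3-methoxy-5-(2,4,6-trimethoxyphenoxy)benzene
Conditions: n-BuLi (2.2 equiv), THF, −78 °C; then MeOH, −78 °C
Reagents that add atoms: none
Why: Same elimination and lithium–chlorine exchange as in step 2; 18 has no acidic proton, and the diaryl and alkyl aryl ethers are inert to n-BuLi at −78 °C.

Step 9
Reactants: 19 1-ethoxy-2-[4-(ethynyloxy)-3,5-dimethoxyphenoxy]-3-methoxy-5-(2,4,6-trimethoxyphenoxy)benzene; 12 4-(Ar2O)-3-ethoxycyclobut-2-en-1-one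
Product: 24 2-(Ar2O)-1-ethoxy-3-methoxy-5-(Ar3O)benzene, via vinylcyclobutenone 20 (not isolated), via dienylketene 21 (not isolated), via cyclohexadienone 22 (not isolated), via phenol 23 (not isolated)
Conditions: 12 (1.3 equiv, slow addition), PhMe, 80 then 110 °C; then K2CO3, MeI, DMF, rt
Reagents that add atoms: iodomethane, CI
Why: Danheiser benzannulation followed by O-methylation. Heating 12 triggers the conrotatory 4π opening already used in step 7, in which the C4 aryloxy donor rotates outward, so the reactive species is once more vinylketene 13, now met by the three-ring ynol ether 19 instead of 3. The ketene C=C of 13 adds to 19 in a [2+2] cycloaddition: the nucleophilic terminal carbon of 19 bonds to the ketene carbonyl carbon (future C2–C3 of ring D) and the oxygen-bearing carbon to the ketene α-carbon (future C1–C6), closing the four-membered ring of 20. A second 4π opening gives dienylketene 21, and ring D closes by a thermal disrotatory 6π electrocyclization between the ketene carbon and the former C4 of 12, giving 22, which enolizes to phenol 23. The closest known reaction type is the benzannulation of cyclobutenones with alkoxy- and siloxyalkynes, which gives resorcinol monoethers with this regiochemistry. The selectivity needed is aryloxy on C1 meta to the new C3 hydroxyl, with the second aryloxy on C4 between two oxygens; it is secured by the polarization of the ynol ether and by the fixed carbon order of 12. No stereocentre is formed and the sp3 centre of 12 is destroyed. The dichloroethenyl ether of ring E is not a ketenophile and should survive, and 23 is methylated in the same flask so that step 10 meets no acidic proton.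

Step 10
Reactants: 24 2-(Ar2O)-1-ethoxy-3-methoxy-5-(Ar3O)benzene
Product: 25 Ar5O–C≡CH (pentamer ethynyl ether)
Conditions: n-BuLi (2.2 equiv), THF, −78 °C; then MeOH, −78 °C
Reagents that add atoms: none
Why: Same unmasking of the latent alkyne as in steps 2 and 8.

Step 11
Reactants: 26 methoxyacetyl chloride; 9 ethoxyethyne
Product: 28 3-ethoxy-4-methoxycyclobut-2-en-1-one, via methoxyketene 27 (not isolated)
Conditions: 9 (2 equiv), Et3N, Et2O, 0 °C to rt, slow addition of 26
Reagents that add atoms: none
Why: Methoxyketene 27 from 26 and Et3N should add to 9 in the same ketene–ynol ether [2+2] cycloaddition as in step 6.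

Step 12
Reactants: 25 Ar5O–C≡CH; 28 3-ethoxy-4-methoxycyclobut-2-en-1-one
Product: 33 3-ethoxy-2-methoxy-5-(Ar5O)phenol, via vinylketene 29 (not isolated), via vinylcyclobutenone 30 (not isolated), via dienylketene 31 (not isolated), via cyclohexadienone 32 (not isolated)
Conditions: 28 (3 equiv), PhMe, 80 then 110 °C; then K2CO3, MeOH, rt
Reagents that add atoms: none
Why: Third Danheiser benzannulation, through 29, 30, 31 and 32, should build ring F with its C4 methoxy, C5 ethoxy and free C3 hydroxyl; the methanolic K2CO3 treatment cleaves any aryl ester formed from 33 and excess 29.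

Step 13
Reactants: 33 3-ethoxy-2-methoxy-5-(Ar5O)phenol
Product: 34 CNP0187343.0 (target)
Conditions: BBr3 (30 equiv), CH2Cl2, −78 °C to rt, Ar; then H2O; extraction and Sephadex LH-20 under Ar
Reagents that add atoms: none
Why: Exhaustive Lewis-acid dealkylation: bromide attacks the alkyl carbon of each borane-complexed methyl or ethyl ether, whereas diaryl ethers offer no alkyl carbon and should stay intact; work-up is kept acidic and air-free because 34 is oxidation-prone.

## Compound list

1 | 2,4,6-trimethoxyphenol | COc1cc(OC)c(O)c(OC)c1 | starting material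
2 | 2-[(E)-1,2-dichloroethenyloxy]-1,3,5-trimethoxybenzene | COc1cc(OC)c(O/C(Cl)=C\Cl)c(OC)c1 | intermediate
3 | 2-(ethynyloxy)-1,3,5-trimethoxybenzene | COc1cc(OC)c(OC#C)c(OC)c1 | intermediate
4 | 4-hydroxy-3,5-dimethoxybenzaldehyde (syringaldehyde) | COc1cc(C=O)cc(OC)c1O | starting material
5 | 4-[(E)-1,2-dichloroethenyloxy]-3,5-dimethoxybenzaldehyde | COc1cc(C=O)cc(OC)c1O/C(Cl)=C\Cl | intermediate
6 | 4-[(E)-1,2-dichloroethenyloxy]-3,5-dimethoxyphenyl formate (not isolated) | COc1cc(OC=O)cc(OC)c1O/C(Cl)=C\Cl | intermediate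
7 | 4-[(E)-1,2-dichloroethenyloxy]-3,5-dimethoxyphenol | COc1cc(O)cc(OC)c1O/C(Cl)=C\Cl | intermediate
8 | 2-{4-[(E)-1,2-dichloroethenyloxy]-3,5-dimethoxyphenoxy}acetic acid | COc1cc(OCC(=O)O)cc(OC)c1O/C(Cl)=C\Cl | intermediate
9 | ethoxyethyne (ethoxyacetylene) | CCOC#C | starting material
10 | 2-{4-[(E)-1,2-dichloroethenyloxy]-3,5-dimethoxyphenoxy}acetyl chloride (not isolated) | COc1cc(OCC(Cl)=O)cc(OC)c1O/C(Cl)=C\Cl | intermediate
11 | 2-(Ar2O)ethen-1-one, aryloxyketene (not isolated) | COc1cc(OC=C=O)cc(OC)c1O/C(Cl)=C\Cl | intermediate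
12 | rac-4-(Ar2O)-3-ethoxycyclobut-2-en-1-one | CCOC1=CC(=O)C1Oc1cc(OC)c(O/C(Cl)=C\Cl)c(OC)c1 | intermediate
13 | (3Z)-4-(Ar2O)-3-ethoxybuta-1,3-dien-1-one, vinylketene (not isolated; formed in step 7 and again in step 9) | O=C=C/C(OCC)=C/Oc1cc(OC)c(O/C(Cl)=C\Cl)c(OC)c1 | intermediate
14 | rac-4-[(Z)-2-(Ar2O)-1-ethoxyethenyl]-3-(Ar1O)cyclobut-2-en-1-one (not isolated) | O=C1C=C(Oc2c(OC)cc(OC)cc2OC)C1/C(OCC)=C/Oc1cc(OC)c(O/C(Cl)=C\Cl)c(OC)c1 | intermediate
15 | (3E,5Z)-6-(Ar2O)-5-ethoxy-3-(Ar1O)hexa-1,3,5-trien-1-one, dienylketene (not isolated) | O=C=C/C(Oc1c(OC)cc(OC)cc1OC)=C\C(OCC)=C\Oc1cc(OC)c(O/C(Cl)=C\Cl)c(OC)c1 | intermediate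
16 | rac-6-(Ar2O)-5-ethoxy-3-(Ar1O)cyclohexa-2,4-dien-1-one (not isolated) | O=C1C=C(Oc2c(OC)cc(OC)cc2OC)C=C(OCC)C1Oc1cc(OC)c(O/C(Cl)=C\Cl)c(OC)c1 | intermediate
17 | 2-(Ar2O)-3-ethoxy-5-(Ar1O)phenol (not isolated) | COc1cc(OC)c(Oc2cc(O)c(Oc3cc(OC)c(O/C(Cl)=C\Cl)c(OC)c3)c(OCC)c2)c(OC)c1 | intermediate
18 | 2-(Ar2O)-1-ethoxy-3-methoxy-5-(Ar1O)benzene | COc1cc(OC)c(Oc2cc(OC)c(Oc3cc(OC)c(O/C(Cl)=C\Cl)c(OC)c3)c(OCC)c2)c(OC)c1 | intermediate
19 | 1-ethoxy-2-[4-(ethynyloxy)-3,5-dimethoxyphenoxy]-3-methoxy-5-(2,4,6-trimethoxyphenoxy)benzene (Ar3O–C≡CH) | COc1cc(OC)c(Oc2cc(OC)c(Oc3cc(OC)c(OC#C)c(OC)c3)c(OCC)c2)c(OC)c1 | intermediate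
20 | rac-4-[(Z)-2-(Ar2O)-1-ethoxyethenyl]-3-(Ar3O)cyclobut-2-en-1-one (not isolated) | O=C1C=C(Oc2c(OC)cc(Oc3c(OC)cc(Oc4c(OC)cc(OC)cc4OC)cc3OCC)cc2OC)C1/C(OCC)=C/Oc1cc(OC)c(O/C(Cl)=C\Cl)c(OC)c1 | intermediate
21 | (3E,5Z)-6-(Ar2O)-5-ethoxy-3-(Ar3O)hexa-1,3,5-trien-1-one, dienylketene (not isolated) | O=C=C/C(Oc1c(OC)cc(Oc2c(OC)cc(Oc3c(OC)cc(OC)cc3OC)cc2OCC)cc1OC)=C\C(OCC)=C\Oc1cc(OC)c(O/C(Cl)=C\Cl)c(OC)c1 | intermediate
22 | rac-6-(Ar2O)-5-ethoxy-3-(Ar3O)cyclohexa-2,4-dien-1-one (not isolated) | O=C1C=C(Oc2c(OC)cc(Oc3c(OC)cc(Oc4c(OC)cc(OC)cc4OC)cc3OCC)cc2OC)C=C(OCC)C1Oc1cc(OC)c(O/C(Cl)=C\Cl)c(OC)c1 | intermediate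
23 | 2-(Ar2O)-3-ethoxy-5-(Ar3O)phenol (not isolated) | COc1cc(OC)c(Oc2cc(OC)c(Oc3cc(OC)c(Oc4cc(O)c(Oc5cc(OC)c(O/C(Cl)=C\Cl)c(OC)c5)c(OCC)c4)c(OC)c3)c(OCC)c2)c(OC)c1 | intermediate
24 | 2-(Ar2O)-1-ethoxy-3-methoxy-5-(Ar3O)benzene | COc1cc(OC)c(Oc2cc(OC)c(Oc3cc(OC)c(Oc4cc(OC)c(Oc5cc(OC)c(O/C(Cl)=C\Cl)c(OC)c5)c(OCC)c4)c(OC)c3)c(OCC)c2)c(OC)c1 | intermediate
25 | Ar5O–C≡CH, pentamer ethynyl ether (rings A to E; ring E 4-(ethynyloxy)-3,5-dimethoxyphenoxy) | COc1cc(OC)c(Oc2cc(OC)c(Oc3cc(OC)c(Oc4cc(OC)c(Oc5cc(OC)c(OC#C)c(OC)c5)c(OCC)c4)c(OC)c3)c(OCC)c2)c(OC)c1 | intermediate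
26 | methoxyacetyl chloride | COCC(Cl)=O | starting material
27 | methoxyketene (not isolated) | COC=C=O | intermediate
28 | rac-3-ethoxy-4-methoxycyclobut-2-en-1-one | CCOC1=CC(=O)C1OC | intermediate
29 | (3Z)-3-ethoxy-4-methoxybuta-1,3-dien-1-one, vinylketene (not isolated) | O=C=C/C(OCC)=C/OC | intermediate
30 | rac-4-[(Z)-1-ethoxy-2-methoxyethenyl]-3-(Ar5O)cyclobut-2-en-1-one (not isolated) | O=C1C=C(Oc2c(OC)cc(Oc3c(OC)cc(Oc4c(OC)cc(Oc5c(OC)cc(Oc6c(OC)cc(OC)cc6OC)cc5OCC)cc4OC)cc3OCC)cc2OC)C1/C(OCC)=C/OC | intermediate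
31 | (3E,5Z)-5-ethoxy-6-methoxy-3-(Ar5O)hexa-1,3,5-trien-1-one, dienylketene (not isolated) | O=C=C/C(Oc1c(OC)cc(Oc2c(OC)cc(Oc3c(OC)cc(Oc4c(OC)cc(Oc5c(OC)cc(OC)cc5OC)cc4OCC)cc3OC)cc2OCC)cc1OC)=C\C(OCC)=C\OC | intermediate
32 | rac-5-ethoxy-6-methoxy-3-(Ar5O)cyclohexa-2,4-dien-1-one (not isolated) | O=C1C=C(Oc2c(OC)cc(Oc3c(OC)cc(Oc4c(OC)cc(Oc5c(OC)cc(Oc6c(OC)cc(OC)cc6OC)cc5OCC)cc4OC)cc3OCC)cc2OC)C=C(OCC)C1OC | intermediate
33 | 3-ethoxy-2-methoxy-5-(Ar5O)phenol (hexamer; ten methyl and three ethyl ethers, one free hydroxyl on ring F) | COc1cc(OC)c(Oc2cc(OC)c(Oc3cc(OC)c(Oc4cc(OC)c(Oc5cc(OC)c(Oc6cc(O)c(OC)c(OCC)c6)c(OC)c5)c(OCC)c4)c(OC)c3)c(OCC)c2)c(OC)c1 | intermediate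
34 | CNP0187343.0: 2-[4-[4-[4-[4-(3,4,5-trihydroxyphenoxy)-3,5-dihydroxyphenoxy]-3,5-dihydroxyphenoxy]-3,5-dihydroxyphenoxy]-3,5-dihydroxyphenoxy]benzene-1,3,5-triol | Oc1cc(O)c(Oc2cc(O)c(Oc3cc(O)c(Oc4cc(O)c(Oc5cc(O)c(Oc6cc(O)c(O)c(O)c6)c(O)c5)c(O)c4)c(O)c3)c(O)c2)c(O)c1 | target

## Step count and least certain steps

Total step count: 13. Longest linear sequence: 10 steps (3, 4, 5, 6, 7, 8, 9, 10, 12, 13).

**Step 9 (key step; steps 7 and 12 share the risk).** The terminal aryl ynol ether may oligomerize at the temperature needed to open 12, before the vinylketene captures it. The vinylketene may also dimerize or acylate the product phenol. The fallback makes vinylketene 13 at or below room temperature by 1,4-dehydrochlorination instead of cyclobutenone opening, so the cycloaddition is separated from the heating. It sets out from 7. Alkylation of 7 with ethyl 4-chloroacetoacetate (NaH, THF) should give ethyl 4-(Ar2O)-3-oxobutanoate F1. HC(OEt)3 with catalytic H2SO4 in EtOH should give ethyl (2E)-4-(Ar2O)-3-ethoxybut-2-enoate F2. LiOH in aqueous THF should give (2E)-4-(Ar2O)-3-ethoxybut-2-enoic acid F3, and (COCl)2 the acid chloride F4. Et3N added to F4 and 19 in CH2Cl2 at 0 °C to rt should give 13, which 19 traps as 20. The fallback comes back to the route at 20; warming to 80 °C then carries 20 through 21 and 22 to 23, and methylation gives 24.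

**Step 8 (and step 10).** The terminal ynol ether may be lost by oligomerization or hydration during isolation, and n-BuLi may add to it. The fallback sets out from 18. The lithium acetylide is quenched with Me3SiCl instead of MeOH to give the stable trimethylsilyl ynol ether F5, which can be purified. Benzannulation of F5 with 12 in PhMe at 80 to 110 °C should give the 2-(trimethylsilyl)phenol F6. Protodesilylation of this electron-rich arylsilane with CF3CO2H in CH2Cl2 should give 23, where the fallback comes back to the route before the methylation to 24.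

**Step 4.** Hydrogen may migrate instead of aryl, giving over-oxidation to the acid, because the para oxygen is a weaker donor as an enol ether. The peracid may also attack the dichloroethenyl ether. The fallback oxidizes first and vinylates later, setting out from 4. Dakin oxidation of 4 (H2O2, NaOH; Na2S2O4 work-up) should give 2,6-dimethoxybenzene-1,4-diol F7. Alkylation of its unhindered, more acidic hydroxyl with tert-butyl bromoacetate (1 equiv, K2CO3, acetone) should give tert-butyl 2-(4-hydroxy-3,5-dimethoxyphenoxy)acetate F8. Trichloroethylene with K2CO3 in DMF should give the dichloroethenyl ether F9, and CF3CO2H should cleave the tert-butyl ester to give 8, where the fallback comes back to the route.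

**Step 13.** Cleavage of the three ethyl ethers may be incomplete, and the free polyphenol may oxidize in air during isolation. The fallback sets out from 33. The crude BBr3 product, after evaporation, is peracetylated (Ac2O, pyridine) to the tetradeca-O-acetate of 34 F10, which can be chromatographed and checked for complete dealkylation. Acid methanolysis (HCl, MeOH, Ar) should then release 34, where the fallback comes back to the route.

## Further compounds

F1 | step 9 | ethyl 4-(Ar2O)-3-oxobutanoate | CCOC(=O)CC(=O)COc1cc(OC)c(O/C(Cl)=C\Cl)c(OC)c1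
F2 | step 9 | ethyl (2E)-4-(Ar2O)-3-ethoxybut-2-enoate | CCOC(=O)/C=C(/OCC)COc1cc(OC)c(O/C(Cl)=C\Cl)c(OC)c1
F3 | step 9 | (2E)-4-(Ar2O)-3-ethoxybut-2-enoic acid | OC(=O)/C=C(/OCC)COc1cc(OC)c(O/C(Cl)=C\Cl)c(OC)c1
F4 | step 9 | (2E)-4-(Ar2O)-3-ethoxybut-2-enoyl chloride | ClC(=O)/C=C(/OCC)COc1cc(OC)c(O/C(Cl)=C\Cl)c(OC)c1
F5 | step 8 | trimethylsilyl-capped ynol ether of 19 (Ar3O–C≡C–SiMe3) | COc1cc(OC)c(Oc2cc(OC)c(Oc3cc(OC)c(OC#C[Si](C)(C)C)c(OC)c3)c(OCC)c2)c(OC)c1
F6 | step 8 | 2-(Ar2O)-3-ethoxy-5-(Ar3O)-6-(trimethylsilyl)phenol | COc1cc(OC)c(Oc2cc(OC)c(Oc3cc(OC)c(Oc4c([Si](C)(C)C)c(O)c(Oc5cc(OC)c(O/C(Cl)=C\Cl)c(OC)c5)c(OCC)c4)c(OC)c3)c(OCC)c2)c(OC)c1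
F7 | step 4 | 2,6-dimethoxybenzene-1,4-diol | COc1cc(O)cc(OC)c1O
F8 | step 4 | tert-butyl 2-(4-hydroxy-3,5-dimethoxyphenoxy)acetate | COc1cc(OCC(=O)OC(C)(C)C)cc(OC)c1O
F9 | step 4 | tert-butyl 2-{4-[(E)-1,2-dichloroethenyloxy]-3,5-dimethoxyphenoxy}acetate | COc1cc(OCC(=O)OC(C)(C)C)cc(OC)c1O/C(Cl)=C\Cl
F10 | step 13 | tetradeca-O-acetate of 34 | CC(=O)Oc1cc(OC(C)=O)c(Oc2cc(OC(C)=O)c(Oc3cc(OC(C)=O)c(Oc4cc(OC(C)=O)c(Oc5cc(OC(C)=O)c(Oc6cc(OC(C)=O)c(OC(C)=O)c(OC(C)=O)c6)c(OC(C)=O)c5)c(OC(C)=O)c4)c(OC(C)=O)c3)c(OC(C)=O)c2)c(OC(C)=O)c1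
A1 | alternative 1 | 2-(benzyloxy)-5-bromo-1,3-dimethoxybenzene | COc1cc(Br)cc(OC)c1OCc1ccccc1
A2 | alternative 1 | 2-(benzyloxy)-1,3-dimethoxy-5-(2,4,6-trimethoxyphenoxy)benzene | COc1cc(OC)c(Oc2cc(OC)c(OCc3ccccc3)c(OC)c2)c(OC)c1
A3 | alternative 2 | 3-(benzyloxy)-2,4-dimethoxy-6-(trimethylsilyl)phenyl trifluoromethanesulfonate | COc1cc([Si](C)(C)C)c(OS(=O)(=O)C(F)(F)F)c(OC)c1OCc1ccccc1
A4 | alternative 3 | 2,6-dimethoxyphenol | COc1cccc(OC)c1O
A5 | alternative 3 | 4-(2,6-dimethoxyphenoxy)-2,6-dimethoxyphenol | COc1cccc(OC)c1Oc1cc(OC)c(O)c(OC)c1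
A6 | alternative 3 | 3,3',5,5'-tetramethoxy-4,4'-diphenoquinone | COC1=CC(=C2C=C(OC)C(=O)C(OC)=C2)C=C(OC)C1=O
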